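The ester is taken back to a silyl-protected primary alcohol. The 1,2-dioxane O1–O2–C3–C4–C5–C6 is cut at C4–C5: these are two plain methylenes between the oxygen-bearing stereocentres C3 and C6, so both C–O bonds can be set on an open-chain peroxide and the ring closed afterwards by olefin metathesis. The open-chain peroxide is cut at O–C6 (hydroperoxide + epoxide) and at O–C3 (hydroperoxide anion + mesylate).
The decalin half is cut at C9′–C11′ (conjugate addition) and at the allylic alcohol (alkyne carboalumination/hydroxymethylation).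
Forward: enone 1 already holds rings A and B and is worked up to the trans-decalin enone 9; the side chain is added and turned into epoxy alcohol 18. Hydroperoxide 25 comes from an Evans aldol. 18 and 25 are joined through O–C6, two vinyl groups are put in place, and the peroxide ring, the only ring made in the route, is closed before the final redox steps.
Stereochemistry: C10′ from 1; C5′ from dissolving-metal reduction; C9′ from cuprate attack anti to the angular methyl; C6 from Sharpless epoxidation (D-tartrate) then inversion; C2 and C3 from the (S)-benzyloxazolidinone aldol then inversion at C3.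

Key step: step 21

Remark: enone 1 is taken as a catalogue compound (it is also the one-pot product of 2-methylcyclohexanone, (S)-1-phenylethylamine and methyl vinyl ketone); unprimed locants refer to the peroxide half (C1 ester carbon, C2, ring O1–O2–C3–C4–C5–C6), primed locants to the decalin (C4′ gem-dimethyl, C10′ angular methyl); DEC = (1S,4aR,8aR)-2,5,5,8a-tetramethyl-1,4,4a,5,6,7,8,8a-octahydronaphthalen-1-yl, TBDPS = tert-butyldiphenylsilyl.

Step 1
Reactants: 1 (R)-4a-methyl-4,4a,5,6,7,8-hexahydronaphthalen-2(3H)-one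
Product: 2 (R)-1,1,4a-trimethyl-3,4,4a,5,6,7-hexahydronaphthalen-2(1H)-one
Conditions: KOtBu (3 equiv), t-BuOH, 25 °C; MeI (4 equiv), 0 → 25 °C
Reagents that add atoms: iodomethane, CI
Why: Deconjugative double α-methylation of the dienolate (the classical gem-dimethylation of a 4-en-3-one): the second methylation outruns reconjugation and leaves the C5′=C6′ alkene out of conjugation, with the quaternary C10′ untouched.

Step 2
Reactants: 2 (R)-1,1,4a-trimethyl-3,4,4a,5,6,7-hexahydronaphthalen-2(1H)-one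
Product: 4 (R)-1,1,4a-trimethyl-1,2,3,4,4a,5,6,7-octahydronaphthalene, via hydrazone 3 (not isolated)
Conditions: N2H4·H2O, KOH, diethylene glycol, 130 → 200 °C
Reagents that add atoms: none
Why: Wolff–Kishner reduction (Huang-Minlon variant) removes the carbonyl through its hydrazone; the alkene has nothing to conjugate with and stays at C5′=C6′.

Step 3
Reactants: 4 (R)-1,1,4a-trimethyl-1,2,3,4,4a,5,6,7-octahydronaphthalene
Product: 5 (S)-4a,8,8-trimethyl-4,4a,5,6,7,8-hexahydronaphthalen-2(3H)-one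
Conditions: Rh2(cap)4 (dirhodium tetracaprolactamate, 1 mol%), t-BuOOH (5 equiv), K2CO3, CH2Cl2, 25 °C
Reagents that add atoms: tert-butyl hydroperoxide, CC(C)(C)OO
Why: Dirhodium-catalysed allylic oxidation with t-BuOOH (radical allylic C–H peroxidation, then ketone formation) can only take place at C7′, the single allylic CH2, as in the 5-ene to 7-ketone oxidation of steroids.

Step 4
Reactants: 5 (S)-4a,8,8-trimethyl-4,4a,5,6,7,8-hexahydronaphthalen-2(3H)-one
Product: 6 (4aS)-3,4a,8,8-tetramethyl-4,4a,5,6,7,8-hexahydronaphthalen-2(3H)-one (C3 epimer mixture)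
Conditions: LDA (LiN(iPr)2), THF, −78 °C; MeI, −78 → 0 °C
Reagents that add atoms: iodomethane, CI
Why: Kinetic α′-deprotonation (there is no γ-hydrogen) and enolate alkylation place the future C8′ methyl; the new centre forms as an epimer mixture and becomes sp2 in step 6.

Step 5
Reactants: 6 (4aS)-3,4a,8,8-tetramethyl-4,4a,5,6,7,8-hexahydronaphthalen-2(3H)-one
Product: 7 (4aS,8aR)-3,4a,8,8-tetramethyl-3,4,4a,5,6,7,8,8a-octahydronaphthalen-2(1H)-one (trans-fused, C3 epimer mixture)
Conditions: Li, NH3 (l)/THF, t-BuOH (1 equiv), −78 °C; NH4Cl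
Reagents that add atoms: none
Why: Dissolving-metal (Birch-type) reduction of the enone: the β-carbanion at C5′ is protonated axially on the face away from the angular C10′ methyl, which sets C5′ and gives the trans-decalin.

Step 6
Reactants: 7 (4aS,8aR)-3,4a,8,8-tetramethyl-3,4,4a,5,6,7,8,8a-octahydronaphthalen-2(1H)-one
Product: 9 (4aS,8aR)-3,4a,8,8-tetramethyl-4a,5,6,7,8,8a-hexahydronaphthalen-2(1H)-one, via silyl enol ether 8 (not isolated)
Conditions: Me3SiCl, NaI, Et3N, MeCN, 25 °C; then Pd(OAc)2 (1.05 equiv), MeCN, 25 °C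
Reagents that add atoms: none
Why: Thermodynamic silyl enol ether formation towards the more substituted C8′ and Saegusa–Ito dehydrogenation with divalent palladium (β-hydride loss from C9′) give the 2-methyl enone; enol ether formed towards C6′ would only regenerate 6, which can be recycled.

Step 7
Reactants: 9 (4aS,8aR)-3,4a,8,8-tetramethyl-4a,5,6,7,8,8a-hexahydronaphthalen-2(1H)-one; 10 (4-bromobut-1-yn-1-yl)trimethylsilane
Product: 12 {[(4R,4aR,8aR)-3,4a,8,8-tetramethyl-4-[4-(trimethylsilyl)but-3-yn-1-yl]-1,4,4a,5,6,7,8,8a-octahydronaphthalen-2-yl]oxy}trimethylsilane, via Grignard reagent 11 (not isolated)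
Conditions: 10, Mg, THF, 40 °C; then CuBr·SMe2 (0.2 equiv), Me3SiCl (2 equiv), HMPA, 9, THF, −78 → −40 °C; Et3N, cold NaHCO3 work-up
Reagents that add atoms: chlorotrimethylsilane, C[Si](C)(C)Cl
Why: Chlorotrimethylsilane-accelerated copper-catalysed conjugate addition of the Grignard reagent: axial attack at C9′ on the face opposite the angular C10′ methyl (the course known from 1α-alkylation of steroidal 1-en-3-ones) sets C9′ with the chain trans to that methyl, and the enolate is held regiospecifically as the silyl enol ether.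

Step 8
Reactants: 12 {[(4R,4aR,8aR)-3,4a,8,8-tetramethyl-4-[4-(trimethylsilyl)but-3-yn-1-yl]-1,4,4a,5,6,7,8,8a-octahydronaphthalen-2-yl]oxy}trimethylsilane
Product: 13 (4R,4aR,8aR)-3,4a,8,8-tetramethyl-4-[4-(trimethylsilyl)but-3-yn-1-yl]-1,4,4a,5,6,7,8,8a-octahydronaphthalen-2-yl trifluoromethanesulfonate
Conditions: MeLi (1.05 equiv), THF, −20 → 0 °C; PhNTf2, −78 → 0 °C
Reagents that add atoms: N-phenylbis(trifluoromethanesulfonimide), O=S(=O)(N(c1ccccc1)S(=O)(=O)C(F)(F)F)C(F)(F)F
Why: Methyllithium cleaves the O–Si bond to the regiodefined lithium enolate, which is O-sulfonylated by PhNTf2 (McMurry–Scott enol triflate synthesis), so the double bond is locked at C7′=C8′; the alkynylsilane is not attacked at this temperature.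

Step 9
Reactants: 13 (4R,4aR,8aR)-3,4a,8,8-tetramethyl-4-[4-(trimethylsilyl)but-3-yn-1-yl]-1,4,4a,5,6,7,8,8a-octahydronaphthalen-2-yl trifluoromethanesulfonate
Product: 14 trimethyl(4-DEC-but-1-yn-1-yl)silane
Conditions: Pd(OAc)2 (5 mol%), PPh3 (10 mol%), HCO2H (2 equiv), Bu3N (3 equiv), DMF, 60 °C
Reagents that add atoms: none
Why: Palladium-catalysed formate reduction of the enol triflate (Cacchi conditions: oxidative addition to zerovalent palladium, formate-to-hydride exchange, reductive elimination) replaces OTf by H without moving the alkene or touching C9′.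

Step 10
Reactants: 14 trimethyl(4-DEC-but-1-yn-1-yl)silane
Product: 15 4-DEC-but-1-yne
Conditions: K2CO3, MeOH, 25 °C
Reagents that add atoms: none
Why: Base-catalysed methanolysis of the C(sp)–Si bond (protodesilylation) frees the terminal alkyne.

Step 11
Reactants: 15 4-DEC-but-1-yne
Product: 17 (2E)-3-methyl-5-DEC-pent-2-en-1-ol, via alkenylalane 16 (not isolated)
Conditions: Me3Al (2.5 equiv), Cp2ZrCl2 (0.25 equiv), CH2Cl2, 0 → 25 °C; then n-BuLi, THF/hexane, −78 °C; (CH2O)n, −78 → 25 °C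
Reagents that add atoms: trimethylaluminium, C[Al](C)C; formaldehyde (from paraformaldehyde), C=O
Why: Negishi zirconium-catalysed carboalumination adds Me and Al syn across the alkyne with the methyl on the inner carbon, and the alkenylalanate is hydroxymethylated by formaldehyde with retention, giving the (E)-allylic alcohol only; the trisubstituted ring alkene does not react.

Step 12
Reactants: 17 (2E)-3-methyl-5-DEC-pent-2-en-1-ol
Product: 18 [(2R,3R)-3-methyl-3-(2-DEC-ethyl)oxiran-2-yl]methanol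
Conditions: Ti(OiPr)4 (10 mol%), D-(−)-diethyl tartrate (12 mol%), t-BuOOH (2 equiv), 4 Å MS, CH2Cl2, −20 °C
Reagents that add atoms: tert-butyl hydroperoxide, CC(C)(C)OO
Why: Sharpless asymmetric epoxidation: the titanium tartrate complex with D-(−)-tartrate delivers oxygen to the face that gives the (2R,3R)-epoxide (reagent control, as for geraniol-type alcohols), and the ring alkene, which has no directing hydroxyl, is left alone.

Step 13
Reactants: 19 (S)-4-benzyl-3-propionyloxazolidin-2-one; 20 acrolein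
Product: 21 (S)-4-benzyl-3-[(2S,3R)-3-hydroxy-2-methylpent-4-enoyl]oxazolidin-2-one
Conditions: Bu2BOTf (1.2 equiv), iPr2NEt (1.3 equiv), CH2Cl2, 0 °C; 20, −78 → 0 °C; pH 7 buffer, MeOH, 30% H2O2, 0 °C
Reagents that add atoms: none
Why: Evans syn-aldol reaction: the (Z)-boron enolate reacts through a Zimmerman–Traxler chair on the face opposite the benzyl group, setting (2S,3R).

Step 14
Reactants: 21 (S)-4-benzyl-3-[(2S,3R)-3-hydroxy-2-methylpent-4-enoyl]oxazolidin-2-one
Product: 22 (2R,3R)-2-methylpent-4-ene-1,3-diol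
Conditions: LiBH4, MeOH (1.1 equiv), Et2O, 0 °C
Reagents that add atoms: none
Why: Hydride attack on the exocyclic imide carbonyl (reductive auxiliary removal) gives the diol and returns the oxazolidinone; no stereocentre is touched.

Step 15
Reactants: 22 (2R,3R)-2-methylpent-4-ene-1,3-diol
Product: 23 (3R,4R)-5-(TBDPS-oxy)-4-methylpent-1-en-3-ol
Conditions: t-BuPh2SiCl (1.05 equiv), imidazole, CH2Cl2, 0 °C
Reagents that add atoms: tert-butylchlorodiphenylsilane, CC(C)(C)[Si](Cl)(c1ccccc1)c1ccccc1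
Why: Steric differentiation in silyl ether formation: the bulky silyl chloride reacts with the primary hydroxyl only.

Step 16
Reactants: 23 (3R,4R)-5-(TBDPS-oxy)-4-methylpent-1-en-3-ol
Product: 24 (3R,4R)-5-(TBDPS-oxy)-4-methylpent-1-en-3-yl methanesulfonate
Conditions: MeSO2Cl, Et3N, CH2Cl2, −30 °C; used cold without chromatography
Reagents that add atoms: methanesulfonyl chloride, CS(=O)(=O)Cl
Why: O-Sulfonylation proceeds with retention because only the O–H bond reacts.

Step 17
Reactants: 24 (3R,4R)-5-(TBDPS-oxy)-4-methylpent-1-en-3-yl methanesulfonate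
Product: 25 tert-butyl{[(2R,3S)-3-hydroperoxy-2-methylpent-4-en-1-yl]oxy}diphenylsilane
Conditions: H2O2 (50% aq., 20 equiv), KOH (2 equiv), MeOH/THF, 0 °C
Reagents that add atoms: hydrogen peroxide, OO
Why: SN2 displacement of the allylic mesylate by hydroperoxide anion (an α-effect nucleophile; Williams–Mosher-type hydroperoxide synthesis) inverts C3 to the 3S configuration needed in the ring.

Step 18
Reactants: 18 [(2R,3R)-3-methyl-3-(2-DEC-ethyl)oxiran-2-yl]methanol; 25 tert-butyl{[(2R,3S)-3-hydroperoxy-2-methylpent-4-en-1-yl]oxy}diphenylsilane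
Product: 26 (2R,3S)-3-{[(3S,4R)-5-(TBDPS-oxy)-4-methylpent-1-en-3-yl]peroxy}-3-methyl-5-DEC-pentane-1,2-diol
Conditions: 25 (3 equiv, excess recovered), BF3·OEt2 (0.2 equiv), Et2O, −78 → −30 °C
Reagents that add atoms: none
Why: Lewis acid-catalysed opening of the trisubstituted epoxide by the hydroperoxide at the tertiary carbon, which best carries positive charge, with backside attack and therefore inversion at C6 (the course established for perhydrolysis of such epoxy alcohols and for hydroperoxide opening of oxetanes).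

Step 19
Reactants: 26 (2R,3S)-3-{[(3S,4R)-5-(TBDPS-oxy)-4-methylpent-1-en-3-yl]peroxy}-3-methyl-5-DEC-pentane-1,2-diol
Product: 27 (2S)-2-{[(3S,4R)-5-(TBDPS-oxy)-4-methylpent-1-en-3-yl]peroxy}-2-methyl-4-DEC-butanal
Conditions: NaIO4, THF/pH 7 buffer, 0 °C
Reagents that add atoms: none
Why: Malaprade glycol cleavage by periodate removes C1 of the diol as formaldehyde and leaves the α-peroxy aldehyde, which has no α-hydrogen and cannot epimerise; peroxide and alkenes are inert to periodate.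

Step 20
Reactants: 27 (2S)-2-{[(3S,4R)-5-(TBDPS-oxy)-4-methylpent-1-en-3-yl]peroxy}-2-methyl-4-DEC-butanal
Product: 28 tert-butyl{[(2R,3S)-2-methyl-3-{[(3S)-3-methyl-5-DEC-pent-1-en-3-yl]peroxy}pent-4-en-1-yl]oxy}diphenylsilane
Conditions: Ph3PCH3Br, KHMDS (KN(SiMe3)2), THF, 0 °C; then 27, −78 → 0 °C
Reagents that add atoms: methylenetriphenylphosphorane, C=P(c1ccccc1)(c1ccccc1)c1ccccc1
Why: Wittig methylenation of a non-enolisable aldehyde; the ylide is added at low temperature so that olefination outruns base-induced (Kornblum–DeLaMare) cleavage of the secondary peroxide.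

Step 21
Reactants: 28 tert-butyl{[(2R,3S)-2-methyl-3-{[(3S)-3-methyl-5-DEC-pent-1-en-3-yl]peroxy}pent-4-en-1-yl]oxy}diphenylsilane
Product: 29 tert-butyl{(2R)-2-[(3S,6S)-6-methyl-6-(2-DEC-ethyl)-3,6-dihydro-1,2-dioxin-3-yl]propoxy}diphenylsilane
Conditions: RuCl2(=CHPh)(H2IMes)(PCy3) (second-generation Grubbs catalyst, 5–10 mol%), CH2Cl2 (0.005 M), 40 °C, argon sparge
Reagents that add atoms: none
Why: Proposed new method: the ruthenium benzylidene should exchange with the less hindered C3 vinyl group, the new alkylidene then adds across the C6 vinyl group held close by the O–O tether, and the ruthenacyclobutane cycloreverts to the C4=C5 alkene and ethene, which is swept out. The closest known reaction types are ring-closing metathesis of bis-allylic ethers to 3,6-dihydro-2H-pyrans and cross-metathesis of alkenes that already carry dialkyl peroxide groups, where ruthenium alkylidenes leave the O–O bond intact. The 1,2-dioxine ring closes in the six-membered ring-closing-metathesis mode, with the cis ring alkene as the only possible geometry. No stereocentre is formed; C3 and C6 were fixed in steps 17 and 18 and are not touched, since neither carbon becomes part of the metallacycle. The step needs chemoselectivity for the two monosubstituted vinyl groups over the trisubstituted C7′=C8′ alkene and over the O–O bond, and ring closure over oligomerisation; the first is secured by the steric shielding of the ring alkene, the last by the 1,6 relationship of the vinyl groups and high dilution.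

Step 22
Reactants: 29 tert-butyl{(2R)-2-[(3S,6S)-6-methyl-6-(2-DEC-ethyl)-3,6-dihydro-1,2-dioxin-3-yl]propoxy}diphenylsilane
Product: 30 tert-butyl{(2R)-2-[(3S,6S)-6-methyl-6-(2-DEC-ethyl)-1,2-dioxan-3-yl]propoxy}diphenylsilane
Conditions: KO2CN=NCO2K (excess), AcOH, MeOH/CH2Cl2, 0 → 25 °C
Reagents that add atoms: none
Why: Diimide transfers H2 in a concerted syn fashion to the strained cis-disubstituted ring alkene, much faster than to the trisubstituted C7′=C8′ alkene, and does not reduce the O–O bond (standard saturation of 3,6-dihydro-1,2-dioxines).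

Step 23
Reactants: 30 tert-butyl{(2R)-2-[(3S,6S)-6-methyl-6-(2-DEC-ethyl)-1,2-dioxan-3-yl]propoxy}diphenylsilane
Product: 31 (2R)-2-[(3S,6S)-6-methyl-6-(2-DEC-ethyl)-1,2-dioxan-3-yl]propan-1-ol
Conditions: HF·pyridine, pyridine/THF, 0 → 25 °C
Reagents that add atoms: none
Why: Fluoride-mediated cleavage of the silyl ether under mildly acidic conditions, which avoid base-induced opening of the peroxide.

Step 24
Reactants: 31 (2R)-2-[(3S,6S)-6-methyl-6-(2-DEC-ethyl)-1,2-dioxan-3-yl]propan-1-ol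
Product: 32 (2S)-2-[(3S,6S)-6-methyl-6-(2-DEC-ethyl)-1,2-dioxan-3-yl]propanoic acid
Conditions: TEMPO (0.2 equiv), PhI(OAc)2 (2.2 equiv), MeCN/H2O (1:1), 25 °C
Reagents that add atoms: water, O
Why: TEMPO/PhI(OAc)2 oxidation (oxoammonium oxidation to the aldehyde, then of its hydrate to the acid) runs at weakly acidic pH, so C2 should not epimerise and the β-peroxide should not be eliminated.

Step 25
Reactants: 32 (2S)-2-[(3S,6S)-6-methyl-6-(2-DEC-ethyl)-1,2-dioxan-3-yl]propanoic acid
Product: 33 methyl (2S)-2-[(3S,6S)-6-methyl-6-{2-[(1S,4aR,8aR)-2,5,5,8a-tetramethyl-1,4,4a,5,6,7,8,8a-octahydronaphthalen-1-yl]ethyl}-1,2-dioxan-3-yl]propanoate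
Conditions: Me3SiCHN2, MeOH/toluene, 0 °C
Reagents that add atoms: (trimethylsilyl)diazomethane, C[Si](C)(C)C=[N+]=[N-]
Why: O-Methylation of the carboxylic acid by (trimethylsilyl)diazomethane in methanol (diazoalkane esterification), neutral and stereochemically innocent.

Compound list
1 | (R)-4a-methyl-4,4a,5,6,7,8-hexahydronaphthalen-2(3H)-one | C[C@]12CCCCC1=CC(=O)CC2 | starting material
2 | (R)-1,1,4a-trimethyl-3,4,4a,5,6,7-hexahydronaphthalen-2(1H)-one | C[C@]12CCCC=C1C(C)(C)C(=O)CC2 | intermediate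
3 | hydrazone of 2 (not isolated) | C[C@]12CCCC=C1C(C)(C)C(=NN)CC2 | intermediate
4 | (R)-1,1,4a-trimethyl-1,2,3,4,4a,5,6,7-octahydronaphthalene | C[C@]12CCCC=C1C(C)(C)CCC2 | intermediate
5 | (S)-4a,8,8-trimethyl-4,4a,5,6,7,8-hexahydronaphthalen-2(3H)-one | C[C@]12CCC(=O)C=C1C(C)(C)CCC2 | intermediate
6 | (4aS)-3,4a,8,8-tetramethyl-4,4a,5,6,7,8-hexahydronaphthalen-2(3H)-one, C3 epimer mixture | C[C@]12CC(C)C(=O)C=C1C(C)(C)CCC2 | intermediate
7 | (4aS,8aR)-3,4a,8,8-tetramethyl-3,4,4a,5,6,7,8,8a-octahydronaphthalen-2(1H)-one, trans-fused, C3 epimer mixture | C[C@]12CC(C)C(=O)C[C@@H]1C(C)(C)CCC2 | intermediate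
8 | trimethyl{[(4aS,8aR)-3,4a,8,8-tetramethyl-1,4,4a,5,6,7,8,8a-octahydronaphthalen-2-yl]oxy}silane (not isolated) | C[C@]12CC(C)=C(O[Si](C)(C)C)C[C@@H]1C(C)(C)CCC2 | intermediate
9 | (4aS,8aR)-3,4a,8,8-tetramethyl-4a,5,6,7,8,8a-hexahydronaphthalen-2(1H)-one | C[C@]12C=C(C)C(=O)C[C@@H]1C(C)(C)CCC2 | intermediate
10 | (4-bromobut-1-yn-1-yl)trimethylsilane | C[Si](C)(C)C#CCCBr | starting material
11 | [4-(trimethylsilyl)but-3-yn-1-yl]magnesium bromide (not isolated) | C[Si](C)(C)C#CCC[Mg]Br | intermediate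
12 | {[(4R,4aR,8aR)-3,4a,8,8-tetramethyl-4-[4-(trimethylsilyl)but-3-yn-1-yl]-1,4,4a,5,6,7,8,8a-octahydronaphthalen-2-yl]oxy}trimethylsilane | C[Si](C)(C)C#CCC[C@H]1C(C)=C(O[Si](C)(C)C)C[C@@H]2C(C)(C)CCC[C@]21C | intermediate
13 | (4R,4aR,8aR)-3,4a,8,8-tetramethyl-4-[4-(trimethylsilyl)but-3-yn-1-yl]-1,4,4a,5,6,7,8,8a-octahydronaphthalen-2-yl trifluoromethanesulfonate | C[Si](C)(C)C#CCC[C@H]1C(C)=C(OS(=O)(=O)C(F)(F)F)C[C@@H]2C(C)(C)CCC[C@]21C | intermediate
14 | trimethyl{4-[(1S,4aR,8aR)-2,5,5,8a-tetramethyl-1,4,4a,5,6,7,8,8a-octahydronaphthalen-1-yl]but-1-yn-1-yl}silane | C[Si](C)(C)C#CCC[C@H]1C(C)=CC[C@@H]2C(C)(C)CCC[C@]21C | intermediate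
15 | 4-[(1S,4aR,8aR)-2,5,5,8a-tetramethyl-1,4,4a,5,6,7,8,8a-octahydronaphthalen-1-yl]but-1-yne | C#CCC[C@H]1C(C)=CC[C@@H]2C(C)(C)CCC[C@]21C | intermediate
16 | dimethyl{(1E)-2-methyl-4-[(1S,4aR,8aR)-2,5,5,8a-tetramethyl-1,4,4a,5,6,7,8,8a-octahydronaphthalen-1-yl]but-1-en-1-yl}alane (not isolated) | C[Al](C)/C=C(\C)CC[C@H]1C(C)=CC[C@@H]2C(C)(C)CCC[C@]21C | intermediate
17 | (2E)-3-methyl-5-[(1S,4aR,8aR)-2,5,5,8a-tetramethyl-1,4,4a,5,6,7,8,8a-octahydronaphthalen-1-yl]pent-2-en-1-ol | OC/C=C(\C)CC[C@H]1C(C)=CC[C@@H]2C(C)(C)CCC[C@]21C | intermediate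
18 | [(2R,3R)-3-methyl-3-{2-[(1S,4aR,8aR)-2,5,5,8a-tetramethyl-1,4,4a,5,6,7,8,8a-octahydronaphthalen-1-yl]ethyl}oxiran-2-yl]methanol | OC[C@H]1O[C@]1(C)CC[C@H]2C(C)=CC[C@@H]3C(C)(C)CCC[C@]32C | intermediate
19 | (S)-4-benzyl-3-propionyloxazolidin-2-one | CCC(=O)N1[C@@H](Cc2ccccc2)COC1=O | starting material
20 | acrolein | C=CC=O | starting material
21 | (S)-4-benzyl-3-[(2S,3R)-3-hydroxy-2-methylpent-4-enoyl]oxazolidin-2-one | C=C[C@@H](O)[C@H](C)C(=O)N1[C@@H](Cc2ccccc2)COC1=O | intermediate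
22 | (2R,3R)-2-methylpent-4-ene-1,3-diol | C=C[C@@H](O)[C@H](C)CO | intermediate
23 | (3R,4R)-5-{[tert-butyl(diphenyl)silyl]oxy}-4-methylpent-1-en-3-ol | C=C[C@@H](O)[C@H](C)CO[Si](c1ccccc1)(c1ccccc1)C(C)(C)C | intermediate
24 | (3R,4R)-5-{[tert-butyl(diphenyl)silyl]oxy}-4-methylpent-1-en-3-yl methanesulfonate | C=C[C@@H](OS(C)(=O)=O)[C@H](C)CO[Si](c1ccccc1)(c1ccccc1)C(C)(C)C | intermediate
25 | tert-butyl{[(2R,3S)-3-hydroperoxy-2-methylpent-4-en-1-yl]oxy}diphenylsilane | C=C[C@H](OO)[C@H](C)CO[Si](c1ccccc1)(c1ccccc1)C(C)(C)C | intermediate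
26 | (2R,3S)-3-{[(3S,4R)-5-{[tert-butyl(diphenyl)silyl]oxy}-4-methylpent-1-en-3-yl]peroxy}-3-methyl-5-[(1S,4aR,8aR)-2,5,5,8a-tetramethyl-1,4,4a,5,6,7,8,8a-octahydronaphthalen-1-yl]pentane-1,2-diol | CC(C)(C)[Si](c1ccccc1)(c1ccccc1)OC[C@@H](C)[C@H](C=C)OO[C@](C)([C@H](O)CO)CC[C@H]1C(C)=CC[C@@H]2C(C)(C)CCC[C@]21C | intermediate
27 | (2S)-2-{[(3S,4R)-5-{[tert-butyl(diphenyl)silyl]oxy}-4-methylpent-1-en-3-yl]peroxy}-2-methyl-4-[(1S,4aR,8aR)-2,5,5,8a-tetramethyl-1,4,4a,5,6,7,8,8a-octahydronaphthalen-1-yl]butanal | CC(C)(C)[Si](c1ccccc1)(c1ccccc1)OC[C@@H](C)[C@H](C=C)OO[C@](C)(C=O)CC[C@H]1C(C)=CC[C@@H]2C(C)(C)CCC[C@]21C | intermediate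
28 | tert-butyl{[(2R,3S)-2-methyl-3-({(3S)-3-methyl-5-[(1S,4aR,8aR)-2,5,5,8a-tetramethyl-1,4,4a,5,6,7,8,8a-octahydronaphthalen-1-yl]pent-1-en-3-yl}peroxy)pent-4-en-1-yl]oxy}diphenylsilane | CC(C)(C)[Si](c1ccccc1)(c1ccccc1)OC[C@@H](C)[C@H](C=C)OO[C@](C)(C=C)CC[C@H]1C(C)=CC[C@@H]2C(C)(C)CCC[C@]21C | intermediate
29 | tert-butyl{(2R)-2-[(3S,6S)-6-methyl-6-{2-[(1S,4aR,8aR)-2,5,5,8a-tetramethyl-1,4,4a,5,6,7,8,8a-octahydronaphthalen-1-yl]ethyl}-3,6-dihydro-1,2-dioxin-3-yl]propoxy}diphenylsilane | CC(C)(C)[Si](c1ccccc1)(c1ccccc1)OC[C@@H](C)[C@@H]1C=C[C@](C)(CC[C@H]2C(C)=CC[C@@H]3C(C)(C)CCC[C@]32C)OO1 | intermediate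
30 | tert-butyl{(2R)-2-[(3S,6S)-6-methyl-6-{2-[(1S,4aR,8aR)-2,5,5,8a-tetramethyl-1,4,4a,5,6,7,8,8a-octahydronaphthalen-1-yl]ethyl}-1,2-dioxan-3-yl]propoxy}diphenylsilane | CC(C)(C)[Si](c1ccccc1)(c1ccccc1)OC[C@@H](C)[C@@H]1CC[C@](C)(CC[C@H]2C(C)=CC[C@@H]3C(C)(C)CCC[C@]32C)OO1 | intermediate
31 | (2R)-2-[(3S,6S)-6-methyl-6-{2-[(1S,4aR,8aR)-2,5,5,8a-tetramethyl-1,4,4a,5,6,7,8,8a-octahydronaphthalen-1-yl]ethyl}-1,2-dioxan-3-yl]propan-1-ol | OC[C@@H](C)[C@@H]1CC[C@](C)(CC[C@H]2C(C)=CC[C@@H]3C(C)(C)CCC[C@]32C)OO1 | intermediate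
32 | (2S)-2-[(3S,6S)-6-methyl-6-{2-[(1S,4aR,8aR)-2,5,5,8a-tetramethyl-1,4,4a,5,6,7,8,8a-octahydronaphthalen-1-yl]ethyl}-1,2-dioxan-3-yl]propanoic acid | OC(=O)[C@@H](C)[C@@H]1CC[C@](C)(CC[C@H]2C(C)=CC[C@@H]3C(C)(C)CCC[C@]32C)OO1 | intermediate
33 | methyl (2S)-2-[(3S,6S)-6-methyl-6-{2-[(1S,4aR,8aR)-2,5,5,8a-tetramethyl-1,4,4a,5,6,7,8,8a-octahydronaphthalen-1-yl]ethyl}-1,2-dioxan-3-yl]propanoate | COC(=O)[C@@H](C)[C@@H]1CC[C@](C)(CC[C@H]2C(C)=CC[C@@H]3C(C)(C)CCC[C@]32C)OO1 | target

Total step count: 25. Longest linear sequence: 20 steps (steps 1–12, then 18–25); steps 13–17 form the five-step side branch to hydroperoxide 25.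

Steps most likely to fail

Step 21. The ruthenium alkylidene may be consumed by attack on the O–O bond, the allylic peroxide may be expelled from the metallacycle, or oligomers may form in place of the ring. The fallback uses known chemistry, the [4+2] addition of singlet oxygen to a 1,3-diene. It sets out from alkyne 15: the alkenylalane 16, generated as in step 11, is not hydroxymethylated but cross-coupled (Negishi coupling, Pd(PPh3)4, ZnCl2, THF) with the vinyl iodide tert-butyl{[(2S,3E)-4-iodo-2-methylbut-3-en-1-yl]oxy}diphenylsilane F4 to give the (3E,5E)-diene tert-butyl{[(2S,3E,5E)-2,6-dimethyl-8-DEC-octa-3,5-dien-1-yl]oxy}diphenylsilane F5. F4 is made from commercial methyl (R)-3-hydroxy-2-methylpropanoate F1 by silylation (t-BuPh2SiCl, imidazole) to methyl (R)-3-(TBDPS-oxy)-2-methylpropanoate F2, reduction with i-Bu2AlH at −78 °C to (R)-3-(TBDPS-oxy)-2-methylpropanal F3 and Takai iodo-olefination (CrCl2, CHI3, THF). Sensitised photooxygenation of F5 (O2, tetraphenylporphyrin, hν, CH2Cl2, −78 °C) should add singlet oxygen across C3 and C6. The addition is suprafacial on the (E,E)-diene, so the C3 side chain and the C6 chain end up cis as in 29. The two diene faces are not differentiated, so 29 would form together with its (3R,6R) diastereomer F6 and would have to be separated by chromatography. The trisubstituted C7′=C8′ alkene can also react with singlet oxygen, so conversion would be kept low. The route is rejoined at 29.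

Step 18. The Lewis acid may trigger a hydride or alkyl shift of the epoxide, acid-induced (Hock-type) cleavage of the allylic hydroperoxide, or ionisation at the tertiary carbon with loss of configuration at C6. The fallback exchanges the roles of the two partners. It sets out from epoxy alcohol 18, which is opened with hydrogen peroxide alone (ethereal H2O2, H3PMo12O40 cat., Et2O, 25 °C; the established perhydrolysis of trisubstituted epoxy alcohols at the tertiary carbon with inversion) to the tertiary hydroperoxide (2R,3S)-3-hydroperoxy-3-methyl-5-DEC-pentane-1,2-diol F7. The cesium peroxide of F7 (CsOH·H2O, DMF, 0 °C; the hydroperoxide is far more acidic than the two hydroxyls) is then O-alkylated with mesylate 24, with inversion at C3. This gives 26, where the route is rejoined.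

Step 17. Attack at the allyl terminus, elimination to the diene or ionisation of the allylic mesylate would erode the regiochemistry and the configuration at C3. The fallback brings in the O–O unit by an ene reaction in place of a substitution. It sets out from alcohol 23: Myers reductive 1,3-transposition (2-nitrobenzenesulfonylhydrazide, PPh3, diethyl azodicarboxylate, THF, −30 → 25 °C) gives the (E)-alkene tert-butyl{[(2S,3E)-2-methylpent-3-en-1-yl]oxy}diphenylsilane F8. Schenck ene reaction with singlet oxygen (O2, tetraphenylporphyrin, hν, CH2Cl2, 0 °C) should abstract a hydrogen of the terminal methyl group and place the hydroperoxide on C3. Little facial bias is expected, so 25 would form together with its C3 epimer F9 and the two would be separated by chromatography. The route is rejoined at 25.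

Further compounds
F1 | step 21 | methyl (R)-3-hydroxy-2-methylpropanoate (commercial) | OC[C@@H](C)C(=O)OC
F2 | step 21 | methyl (R)-3-{[tert-butyl(diphenyl)silyl]oxy}-2-methylpropanoate | CC(C)(C)[Si](c1ccccc1)(c1ccccc1)OC[C@@H](C)C(=O)OC
F3 | step 21 | (R)-3-{[tert-butyl(diphenyl)silyl]oxy}-2-methylpropanal | CC(C)(C)[Si](c1ccccc1)(c1ccccc1)OC[C@@H](C)C=O
F4 | step 21 | tert-butyl{[(2S,3E)-4-iodo-2-methylbut-3-en-1-yl]oxy}diphenylsilane | CC(C)(C)[Si](c1ccccc1)(c1ccccc1)OC[C@@H](C)/C=C/I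
F5 | step 21 | tert-butyl{[(2S,3E,5E)-2,6-dimethyl-8-[(1S,4aR,8aR)-2,5,5,8a-tetramethyl-1,4,4a,5,6,7,8,8a-octahydronaphthalen-1-yl]octa-3,5-dien-1-yl]oxy}diphenylsilane | CC(C)(C)[Si](c1ccccc1)(c1ccccc1)OC[C@@H](C)/C=C/C=C(\C)CC[C@H]1C(C)=CC[C@@H]2C(C)(C)CCC[C@]21C
F6 | step 21 | (3R,6R) diastereomer of 29 | CC(C)(C)[Si](c1ccccc1)(c1ccccc1)OC[C@@H](C)[C@H]1C=C[C@@](C)(CC[C@H]2C(C)=CC[C@@H]3C(C)(C)CCC[C@]32C)OO1
F7 | step 18 | (2R,3S)-3-hydroperoxy-3-methyl-5-[(1S,4aR,8aR)-2,5,5,8a-tetramethyl-1,4,4a,5,6,7,8,8a-octahydronaphthalen-1-yl]pentane-1,2-diol | OO[C@](C)([C@H](O)CO)CC[C@H]1C(C)=CC[C@@H]2C(C)(C)CCC[C@]21C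
F8 | step 17 | tert-butyl{[(2S,3E)-2-methylpent-3-en-1-yl]oxy}diphenylsilane | C/C=C/[C@H](C)CO[Si](c1ccccc1)(c1ccccc1)C(C)(C)C
F9 | step 17 | C3 epimer of 25, tert-butyl{[(2R,3R)-3-hydroperoxy-2-methylpent-4-en-1-yl]oxy}diphenylsilane | C=C[C@@H](OO)[C@H](C)CO[Si](c1ccccc1)(c1ccccc1)C(C)(C)C
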